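**Retrosynthetic overview**
1. Locants used in the text: C1 is the O-bearing ring-fusion CH, C2–C13 run round the 14-membered ring (C8 carries OAc), and C14 is the second ring-fusion CH. The target is a trans-fused α-methylene-γ-butyrolactone on an all-E cyclotetradecatriene.
2. Enabling feature: in the lactone ring, the exocyclic CH2=C(α) and C14 form an allyl unit whose inner end C14 belongs to both rings. The methylene lactone is therefore the SN2′ product of a flat 3-(bromomethyl)furan-2(5H)-one, which allows the cut C13–C14.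
3. C13 becomes a nucleophile by hydroboration of the terminal vinyl group of a C10=C11–C12=C13 diene. One pot then closes the large ring, sets C14 and unveils the methylene group.
4. The linear precursor comes from geraniol (C1–C8), a 1-methylallenylboronate (C9–C11, sets C8), vinyl bromide (C12–C13), a vinylzinc reagent (C14, sets C1) and 2-(bromomethyl)acrylic acid (lactone carbons).
5. Ring order: the butenolide ring is closed first (ring-closing metathesis, step 12) and the 14-membered carbocycle last (step 13).

Key step: step 13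

Remark: the sense of induction of (R)-TRIP (step 5) and (+)-MIB (step 10) is assigned by analogy with aryl and alkenyl aldehydes; if a model run shows the opposite sense, the antipodal catalyst is used.

Step 1
Reactants: 1 geraniol
Product: 2 geranyl tert-butyldimethylsilyl ether
Conditions: TBSCl, imidazole, DMF, 0 °C to rt
Reagents that add atoms: tert-butyldimethylsilyl chloride CC(C)(C)[Si](C)(C)Cl
Why: Imidazole-assisted O-silylation of a primary allylic alcohol, which makes no stereocentre and leaves both alkenes untouched.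

Step 2
Reactants: 2 geranyl tert-butyldimethylsilyl ether
Product: 4 (2E,6E)-8-[(tert-butyldimethylsilyl)oxy]-2,6-dimethylocta-2,6-dienal, via allylic alcohol 3 (not isolated)
Conditions: SeO2 (cat.), t-BuOOH, salicylic acid (cat.), CH2Cl2, 0 °C to rt; crude mixture, MnO2, CH2Cl2, rt
Reagents that add atoms: tert-butyl hydroperoxide CC(C)(C)OO
Why: Selenium dioxide allylic oxidation (ene reaction, then [2,3]-shift) should attack the E-methyl group of the more electron-rich terminal alkene, and MnO2 should then carry the allylic alcohol part of the crude product on to the same E-enal.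

Step 3
Reactants: 5 but-2-yn-1-ol
Product: 6 but-2-yn-1-yl methyl carbonate
Conditions: ClCO2Me, pyridine, CH2Cl2, 0 °C
Reagents that add atoms: methyl chloroformate COC(=O)Cl
Why: Simple O-acylation of a primary propargylic alcohol with a chloroformate.

Step 4
Reactants: 6 but-2-yn-1-yl methyl carbonate
Product: 7 2-(buta-2,3-dien-2-yl)-4,4,5,5-tetramethyl-1,3,2-dioxaborolane (1-methylallenyl-Bpin)
Conditions: B2pin2, CuOt-Bu (5 mol %), Xantphos (5 mol %), THF, rt
Reagents that add atoms: bis(pinacolato)diboron CC1(C)OB(OC1(C)C)B1OC(C)(C)C(C)(C)O1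
Why: Copper(I)-boryl SN2′ substitution of a propargylic carbonate should place boron on the methyl-bearing alkyne carbon, while loss of CO2 returns a copper alkoxide that keeps the cycle running.

Step 5
Reactants: 4 (2E,6E)-8-[(tert-butyldimethylsilyl)oxy]-2,6-dimethylocta-2,6-dienal; 7 1-methylallenyl-Bpin
Product: 8 (5R,6E,10E)-12-[(tert-butyldimethylsilyl)oxy]-6,10-dimethyldodeca-6,10-dien-2-yn-5-ol
Conditions: (R)-TRIP (5 mol %), 4 Å MS, toluene, −20 °C; aq. NaHCO3
Reagents that add atoms: none
Why: Chiral phosphoric acid catalysed allenylboration runs through a closed six-membered SE2′ transition state that can only give the homopropargylic alcohol, and the catalyst bound to the boronate should expose the Re face of the enal and so set the (R)-carbinol centre C8.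

Step 6
Reactants: 8 (5R,6E,10E)-12-[(tert-butyldimethylsilyl)oxy]-6,10-dimethyldodeca-6,10-dien-2-yn-5-ol
Product: 10 (3E,6R,7E,11E)-13-[(tert-butyldimethylsilyl)oxy]-3,7,11-trimethyltrideca-1,3,7,11-tetraen-6-ol, via bis-zirconocene alkenyl alkoxide 9 (not isolated)
Conditions: Cp2Zr(H)Cl (2.5 equiv), THF, rt to 40 °C; vinyl bromide, Pd(PPh3)4 (5 mol %), ZnCl2 (cat.), THF, rt; water
Reagents that add atoms: vinyl bromide C=CBr
Why: Hydrozirconation is a syn addition that excess reagent equilibrates to the less hindered methyl-bearing carbon, and the Negishi-type alkenyl–alkenyl coupling keeps the geometry, so the E-trisubstituted terminal diene should result.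

Step 7
Reactants: 10 (3E,6R,7E,11E)-13-[(tert-butyldimethylsilyl)oxy]-3,7,11-trimethyltrideca-1,3,7,11-tetraen-6-ol
Product: 11 (3E,6R,7E,11E)-13-[(tert-butyldimethylsilyl)oxy]-3,7,11-trimethyltrideca-1,3,7,11-tetraen-6-yl acetate
Conditions: Ac2O, pyridine, DMAP (cat.), CH2Cl2, 0 °C to rt
Reagents that add atoms: acetic anhydride CC(=O)OC(C)=O
Why: DMAP-catalysed O-acetylation takes place at oxygen, so the C8 configuration is kept.

Step 8
Reactants: 11 (3E,6R,7E,11E)-13-[(tert-butyldimethylsilyl)oxy]-3,7,11-trimethyltrideca-1,3,7,11-tetraen-6-yl acetate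
Product: 12 (3E,6R,7E,11E)-13-hydroxy-3,7,11-trimethyltrideca-1,3,7,11-tetraen-6-yl acetate
Conditions: HF·pyridine, pyridine, THF, 0 °C to rt
Reagents that add atoms: none
Why: Buffered fluoride desilylation removes the primary silyl ether without touching the secondary allylic acetate or the diene.

Step 9
Reactants: 12 (3E,6R,7E,11E)-13-hydroxy-3,7,11-trimethyltrideca-1,3,7,11-tetraen-6-yl acetate
Product: 13 (3E,6R,7E,11E)-3,7,11-trimethyl-13-oxotrideca-1,3,7,11-tetraen-6-yl acetate
Conditions: MnO2, CH2Cl2, rt
Reagents that add atoms: none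
Why: Neutral MnO2 oxidation of the only free (allylic) alcohol should give the E-enal without isomerisation.

Step 10
Reactants: 13 (3E,6R,7E,11E)-3,7,11-trimethyl-13-oxotrideca-1,3,7,11-tetraen-6-yl acetate
Product: 14 (3E,6R,7E,11E,13R)-13-hydroxy-3,7,11-trimethylpentadeca-1,3,7,11,14-pentaen-6-yl acetate
Conditions: vinylMgBr + ZnCl2 (2:1), THF/dioxane, filtered; (+)-MIB (10 mol %), toluene, 0 °C; water
Reagents that add atoms: vinylmagnesium bromide C=C[Mg]Br
Why: Amino-alcohol-catalysed asymmetric alkenylzinc addition tolerates the acetate, and the (+)-MIB zinc complex should deliver vinyl to the Re face of the enal and so set the (R)-carbinol that becomes C1.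

Step 11
Reactants: 14 (3E,6R,7E,11E,13R)-13-hydroxy-3,7,11-trimethylpentadeca-1,3,7,11,14-pentaen-6-yl acetate; 15 2-(bromomethyl)acrylic acid
Product: 16 (3R,4E,8E,10R,12E)-10-acetoxy-5,9,13-trimethylpentadeca-1,4,8,12,14-pentaen-3-yl 2-(bromomethyl)prop-2-enoate
Conditions: DCC, DMAP (5 mol %), CH2Cl2, −10 °C to rt
Reagents that add atoms: none
Why: Steglich esterification acylates the acid-sensitive bis-allylic alcohol at oxygen under near-neutral conditions, so C1 keeps its configuration and little DMAP is offered to the allylic bromide.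

Step 12
Reactants: 16 (3R,4E,8E,10R,12E)-10-acetoxy-5,9,13-trimethylpentadeca-1,4,8,12,14-pentaen-3-yl 2-(bromomethyl)prop-2-enoate
Product: 17 (5S)-3-(bromomethyl)-5-[(1E,5E,7R,9E)-7-acetoxy-2,6,10-trimethyldodeca-1,5,9,11-tetraen-1-yl]furan-2(5H)-one
Conditions: Hoveyda–Grubbs 2nd-generation catalyst (10 mol %), 1,4-benzoquinone (20 mol %), toluene (1 mM), 70 °C, Ar sparge
Reagents that add atoms: none
Why: Ring-closing metathesis of the carbinol vinyl group onto the α-substituted acrylate closes the five-membered ring irreversibly under neutral conditions that spare the acidic O–CH centre, whose descriptor changes to S only through the CIP ranking.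

Step 13
Reactants: 17 (5S)-3-(bromomethyl)-5-[(1E,5E,7R,9E)-7-acetoxy-2,6,10-trimethyldodeca-1,5,9,11-tetraen-1-yl]furan-2(5H)-one
Product: 19 (3aR,6E,9R,10E,14E,15aS)-6,10,14-trimethyl-3-methylidene-2-oxo-2,3,3a,4,5,8,9,12,13,15a-decahydrocyclotetradeca[b]furan-9-yl acetate (target), via B-alkyl-9-BBN borane 18 (not isolated)
Conditions: 9-BBN-H dimer (0.55 equiv), THF, 0 °C to rt; this solution and KOt-Bu (1.0 equiv, THF) added in parallel by syringe pump (12 h) to CuOAc (25 mol %), THF, 30 °C, final 1 mM
Reagents that add atoms: none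
Why: Proposed new method: the terminal vinyl group of the diene is the only unhindered, electron-rich monosubstituted alkene in 17, so 9-BBN-H should add there alone with boron on the end carbon (18), and tert-butoxide then turns the borane into a borate that hands its primary alkyl group to copper(I). The alkylcopper should bind the electron-poor butenolide C=C, add oxidatively at the β-carbon C14 with loss of bromide from the CH2Br group (anti-SN2′, equally written as conjugate addition followed by E1cB loss of bromide) and reductively eliminate, so that the ring bond C13–C14, the ring-fusion stereocentre and the exocyclic methylene arise together. The closest known reaction types are the copper-catalysed γ-selective allyl–alkyl coupling of B-alkyl-9-BBN reagents with allylic phosphates and halides and the organocopper SN2′ substitution of 2-(bromomethyl)acrylates, and what is new is the butenolide electrophile and the intramolecular macrocyclic setting. The 14-membered ring closes in a 14-exo-trig mode, since the α-carbon of the attacked C=C stays outside the new ring. The new stereocentre C14 is controlled by the existing stereocentre C1, because copper and then carbon enter the flat ring on the face opposite to the alkenyl substituent, which gives the trans fusion that the twelve-atom all-E tether should span with less strain. γ- over α-attack is secured by the lactone carbonyl that polarises C14, cyclisation over oligomerisation by the slow parallel addition at about 1 mM, and the configuration of the acidic O–CH centre by never letting free alkoxide build up.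

**Compound list**
1 | geraniol, (2E)-3,7-dimethylocta-2,6-dien-1-ol | CC(C)=CCC/C(C)=C/CO | starting material
2 | geranyl tert-butyldimethylsilyl ether | CC(C)=CCC/C(C)=C/CO[Si](C)(C)C(C)(C)C | intermediate
3 | (2E,6E)-8-[(tert-butyldimethylsilyl)oxy]-2,6-dimethylocta-2,6-dien-1-ol | OC/C(C)=C/CC/C(C)=C/CO[Si](C)(C)C(C)(C)C | intermediate
4 | (2E,6E)-8-[(tert-butyldimethylsilyl)oxy]-2,6-dimethylocta-2,6-dienal | O=C/C(C)=C/CC/C(C)=C/CO[Si](C)(C)C(C)(C)C | intermediate
5 | but-2-yn-1-ol | CC#CCO | starting material
6 | but-2-yn-1-yl methyl carbonate | CC#CCOC(=O)OC | intermediate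
7 | 2-(buta-2,3-dien-2-yl)-4,4,5,5-tetramethyl-1,3,2-dioxaborolane | C=C=C(C)B1OC(C)(C)C(C)(C)O1 | intermediate
8 | (5R,6E,10E)-12-[(tert-butyldimethylsilyl)oxy]-6,10-dimethyldodeca-6,10-dien-2-yn-5-ol | CC#CC[C@@H](O)/C(C)=C/CC/C(C)=C/CO[Si](C)(C)C(C)(C)C | intermediate
9 | (E)-alkenylzirconocene chloride from 8, Zr on the methyl-bearing alkene carbon and cis to the new vinylic H, carbinol oxygen bound as zirconocene chloride alkoxide (Cp drawn σ-bonded) | C/C(=C\C[C@@H](O[Zr](Cl)(C1C=CC=C1)C1C=CC=C1)/C(C)=C/CC/C(C)=C/CO[Si](C)(C)C(C)(C)C)[Zr](Cl)(C1C=CC=C1)C1C=CC=C1 | intermediate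
10 | (3E,6R,7E,11E)-13-[(tert-butyldimethylsilyl)oxy]-3,7,11-trimethyltrideca-1,3,7,11-tetraen-6-ol | C=C/C(C)=C/C[C@@H](O)/C(C)=C/CC/C(C)=C/CO[Si](C)(C)C(C)(C)C | intermediate
11 | (3E,6R,7E,11E)-13-[(tert-butyldimethylsilyl)oxy]-3,7,11-trimethyltrideca-1,3,7,11-tetraen-6-yl acetate | C=C/C(C)=C/C[C@@H](OC(C)=O)/C(C)=C/CC/C(C)=C/CO[Si](C)(C)C(C)(C)C | intermediate
12 | (3E,6R,7E,11E)-13-hydroxy-3,7,11-trimethyltrideca-1,3,7,11-tetraen-6-yl acetate | C=C/C(C)=C/C[C@@H](OC(C)=O)/C(C)=C/CC/C(C)=C/CO | intermediate
13 | (3E,6R,7E,11E)-3,7,11-trimethyl-13-oxotrideca-1,3,7,11-tetraen-6-yl acetate | C=C/C(C)=C/C[C@@H](OC(C)=O)/C(C)=C/CC/C(C)=C/C=O | intermediate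
14 | (3E,6R,7E,11E,13R)-13-hydroxy-3,7,11-trimethylpentadeca-1,3,7,11,14-pentaen-6-yl acetate | C=C/C(C)=C/C[C@@H](OC(C)=O)/C(C)=C/CC/C(C)=C/[C@H](O)C=C | intermediate
15 | 2-(bromomethyl)acrylic acid | C=C(CBr)C(=O)O | starting material
16 | (3R,4E,8E,10R,12E)-10-acetoxy-5,9,13-trimethylpentadeca-1,4,8,12,14-pentaen-3-yl 2-(bromomethyl)prop-2-enoate | C=C/C(C)=C/C[C@@H](OC(C)=O)/C(C)=C/CC/C(C)=C/[C@H](OC(=O)C(=C)CBr)C=C | intermediate
17 | (5S)-3-(bromomethyl)-5-[(1E,5E,7R,9E)-7-acetoxy-2,6,10-trimethyldodeca-1,5,9,11-tetraen-1-yl]furan-2(5H)-one | C=C/C(C)=C/C[C@@H](OC(C)=O)/C(C)=C/CC/C(C)=C/[C@H]1C=C(CBr)C(=O)O1 | intermediate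
18 | B-alkyl-9-BBN from 17, boron on the former terminal diene carbon | C1CC2CCCC(C1)B2CC/C(C)=C/C[C@@H](OC(C)=O)/C(C)=C/CC/C(C)=C/[C@H]1C=C(CBr)C(=O)O1 | intermediate
19 | (3aR,6E,9R,10E,14E,15aS)-6,10,14-trimethyl-3-methylidene-2-oxo-2,3,3a,4,5,8,9,12,13,15a-decahydrocyclotetradeca[b]furan-9-yl acetate | C=C1C(=O)O[C@H]2/C=C(\C)CC/C=C(\C)[C@H](OC(C)=O)C/C=C(\C)CC[C@H]12 | target

Total step count: 13. Longest linear sequence: 11 (steps 1, 2 and 5–13).

**Steps most likely to fail**

Step 13.
- What may go wrong: boron-to-copper transfer may be too slow at high dilution, so that oligomerisation or protodeboronation overtakes ring closure. Free alkoxide may enolise the O–CH centre of the butenolide and erode its configuration. Attack at the CH2Br carbon may compete.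
- Fallback (sets out from 9, comes back at 19, known chemistry only): the same ring is still closed last, but at its sp2–sp3 bond C11–C12 by a B-alkyl Suzuki–Miyaura macrocyclisation. Zirconocene 9 is quenched with iodine instead of being vinylated, which should give the (E)-vinyl iodide alcohol F1. The operations of steps 7–12 are then run on the iodide series. They should give in turn the acetate F2, the primary allylic alcohol F3, the enal F4, the (R)-vinyl carbinol F5, the 2-(bromomethyl)acrylate ester F6 and the 3-(bromomethyl)butenolide F7; in this series the metathesis meets no diene. Vinylmagnesium bromide with catalytic CuBr·SMe2 in THF at −78 °C should displace bromide in the SN2′ sense, anti to the side chain, to give the trans-4-vinyl-3-methylene lactone F8. 9-BBN-H should add only to this vinyl group to give the B-alkyl-9-BBN borane F9. Pd(dppf)Cl2, AsPh3 and Cs2CO3 in DMF/THF/water at high dilution should then couple F9 with the vinyl iodide, with retention of the E geometry, to give 19.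

Step 12.
- What may go wrong: the ruthenium carbene may load onto the terminal vinyl group of the diene instead of the carbinol vinyl group. This would lead to cross-metathesis, oligomerisation and trapping of the catalyst as a sluggish vinylcarbene before the hindered, electron-poor 1,1-disubstituted alkene is reached.
- Fallback (sets out from 13, comes back at 17): a relay ring-closing metathesis delivers the carbene to C14 on purpose. Hept-1-en-6-yne is converted by hydrozirconation and zirconium–zinc exchange with Me2Zn into (E)-hepta-1,6-dienyl(methyl)zinc F10. With (+)-MIB this reagent should add to enal 13 to give the relay carbinol F11. Steglich esterification with 15 should give the relay ester F12. The catalyst should enter at the unhindered terminal alkene of the relay arm, expel cyclopentene, and so arrive at C14 next to the acrylate, where closure to 17 follows.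

Step 5.
- What may go wrong: the methyl group on the boron-bearing carbon of 7 may crowd the closed transition state, which would slow the addition and lower the facial selectivity at C8.
- Fallback (sets out from 4, comes back at 8): the methyl group is added afterwards. Commercial allenylboronic acid pinacol ester with (R)-TRIP, the parent case of this reaction type, should give the terminal homopropargylic alcohol F13. Its O,C-dianion (n-BuLi, 2.1 equiv, THF/DMPU, −78 °C) should then be methylated at carbon with MeI (1.0 equiv) to give 8.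

**Further compounds**
F1 | step 13 | (2E,5R,6E,10E)-12-[(tert-butyldimethylsilyl)oxy]-2-iodo-6,10-dimethyldodeca-2,6,10-trien-5-ol | C/C(I)=C\C[C@@H](O)/C(C)=C/CC/C(C)=C/CO[Si](C)(C)C(C)(C)C
F2 | step 13 | (2E,5R,6E,10E)-12-[(tert-butyldimethylsilyl)oxy]-2-iodo-6,10-dimethyldodeca-2,6,10-trien-5-yl acetate | C/C(I)=C\C[C@@H](OC(C)=O)/C(C)=C/CC/C(C)=C/CO[Si](C)(C)C(C)(C)C
F3 | step 13 | (2E,5R,6E,10E)-12-hydroxy-2-iodo-6,10-dimethyldodeca-2,6,10-trien-5-yl acetate | C/C(I)=C\C[C@@H](OC(C)=O)/C(C)=C/CC/C(C)=C/CO
F4 | step 13 | (2E,5R,6E,10E)-2-iodo-6,10-dimethyl-12-oxododeca-2,6,10-trien-5-yl acetate | C/C(I)=C\C[C@@H](OC(C)=O)/C(C)=C/CC/C(C)=C/C=O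
F5 | step 13 | (2E,5R,6E,10E,12R)-12-hydroxy-2-iodo-6,10-dimethyltetradeca-2,6,10,13-tetraen-5-yl acetate | C/C(I)=C\C[C@@H](OC(C)=O)/C(C)=C/CC/C(C)=C/[C@H](O)C=C
F6 | step 13 | (3R,4E,8E,10R,12E)-10-acetoxy-13-iodo-5,9-dimethyltetradeca-1,4,8,12-tetraen-3-yl 2-(bromomethyl)prop-2-enoate | C/C(I)=C\C[C@@H](OC(C)=O)/C(C)=C/CC/C(C)=C/[C@H](OC(=O)C(=C)CBr)C=C
F7 | step 13 | (5S)-3-(bromomethyl)-5-[(1E,5E,7R,9E)-7-acetoxy-10-iodo-2,6-dimethylundeca-1,5,9-trien-1-yl]furan-2(5H)-one | C/C(I)=C\C[C@@H](OC(C)=O)/C(C)=C/CC/C(C)=C/[C@H]1C=C(CBr)C(=O)O1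
F8 | step 13 | (4R,5S)-4-ethenyl-3-methylidene-5-[(1E,5E,7R,9E)-7-acetoxy-10-iodo-2,6-dimethylundeca-1,5,9-trien-1-yl]oxolan-2-one (trans) | C/C(I)=C\C[C@@H](OC(C)=O)/C(C)=C/CC/C(C)=C/[C@@H]1OC(=O)C(=C)[C@H]1C=C
F9 | step 13 | B-alkyl-9-BBN from F8, boron on the former terminal vinyl carbon | C/C(I)=C\C[C@@H](OC(C)=O)/C(C)=C/CC/C(C)=C/[C@@H]1OC(=O)C(=C)[C@H]1CCB1C2CCCC1CCC2
F10 | step 12 | (E)-hepta-1,6-dienyl(methyl)zinc | C=CCCC/C=C/[Zn]C
F11 | step 12 | (3E,6R,7E,11E,13R,14E)-13-hydroxy-3,7,11-trimethylicosa-1,3,7,11,14,19-hexaen-6-yl acetate | C=C/C(C)=C/C[C@@H](OC(C)=O)/C(C)=C/CC/C(C)=C/[C@H](O)/C=C/CCCC=C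
F12 | step 12 | 2-(bromomethyl)prop-2-enoate ester of F11 at the 13-hydroxy group | C=C/C(C)=C/C[C@@H](OC(C)=O)/C(C)=C/CC/C(C)=C/[C@H](OC(=O)C(=C)CBr)/C=C/CCCC=C
F13 | step 5 | (4R,5E,9E)-11-[(tert-butyldimethylsilyl)oxy]-5,9-dimethylundeca-5,9-dien-1-yn-4-ol | C#CC[C@@H](O)/C(C)=C/CC/C(C)=C/CO[Si](C)(C)C(C)(C)C
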